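**Retrosynthetic overview**
1. Calbistrin D ⇒ final Heck coupling (side-chain C5–C6) of a terminal-diene triol with (2E,4Z)-5-iodohexa-2,4-dienoic acid.
2. Diene hydroxy ester ⇒ catalyst-controlled anti reductive aldol (new step) between the C8 acrylate of the decalin core and (E)-2-methylpenta-2,4-dienal, setting both side-chain stereocentres.
3. Core ⇒ β-face MeLi addition and formaldehyde aldol on a 1-acetyl dienone ⇒ key semipinacol 1,2-methyl shift of an epoxy carbinol (creates quaternary C1 and the acetyl group) ⇒ MeLi opening of a tricyclic α-alkylidene γ-lactone.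
4. Lactone ⇒ ring-closing metathesis, α-methylenation, hydride reduction/lactonisation and deconjugative dienolate alkylation of (R)-3-butenyl-5-methylcyclohexenone.
5. Ring order: ring A (purchased) → temporary γ-lactone ring → ring B (metathesis) → lactone ring opened before the 1,2-shift.

Assumption: compounds 1, 2, 25 and 26 are taken as purchasable; decalin locants C1–C8a follow the target core (C1 = acyl-bearing quaternary carbon, C2 = carbinol, C8 = ester carbinol carbon), β = face of H-8a, α = opposite face.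

**Step 1**
Reactants: 1 (R)-5-methylcyclohex-2-en-1-one; 2 but-3-en-1-ylmagnesium bromide
Product: 3 {[(3R,5R)-3-(but-3-en-1-yl)-5-methylcyclohex-1-en-1-yl]oxy}trimethylsilane
Conditions: CuBr·SMe2 (5 mol %), Me3SiCl, THF, −78 °C
Reagents that add atoms: chlorotrimethylsilane, C[Si](C)(C)Cl
Why: Copper-catalysed conjugate addition with in situ silyl trapping, in which the organocopper adds anti to the ring methyl (a centre erased in step 2) and the enol ether fixes the site of the next dehydrogenation.

**Step 2**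
Reactants: 3
Product: 4 (R)-3-(but-3-en-1-yl)-5-methylcyclohex-2-en-1-one
Conditions: Pd(OAc)2 (1.05 equiv), MeCN, 25 °C
Reagents that add atoms: none
Why: Saegusa–Ito dehydrogenation, in which the palladium enolate undergoes β-hydride elimination toward C3 and returns the enone with the butenyl group in place while C5 is untouched.

**Step 3**
Reactants: 4; 5 methyl bromoacetate
Product: 6 methyl 2-[(1R,4S)-2-(but-3-en-1-yl)-4-methyl-6-oxocyclohex-2-en-1-yl]acetate
Conditions: KOt-Bu (1.0 equiv), THF/t-BuOH, 0 °C; then 5, −78 to −20 °C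
Reagents that add atoms: none
Why: Deconjugative α-alkylation of the thermodynamic endocyclic dienolate, where the electrophile enters at the α-carbon anti to the ring methyl to give the 2,5-trans (menthone-like, also thermodynamically preferred) C8a centre and moves the double bond to C4a=C5.

**Step 4**
Reactants: 6
Product: 8 (3aR,6S,7aS)-4-(but-3-en-1-yl)-6-methyl-3a,6,7,7a-tetrahydro-1-benzofuran-2(3H)-one, via hydroxy ester 7 (not isolated)
Conditions: LiBH(s-Bu)3, THF, −78 °C; H2O; then pyridinium p-toluenesulfonate (cat.), toluene, 60 °C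
Reagents that add atoms: none
Why: Bulky-hydride ketone reduction then lactonisation, in which equatorial hydride attack gives the axial C8 alkoxide cis to the acetate arm and only this isomer closes to the cis-fused γ-lactone, setting C8 trans to the ring methyl.

**Step 5**
Reactants: 8
Product: 11 (3aS,6S,7aS)-4-(but-3-en-1-yl)-6-methyl-3-methylidene-3a,6,7,7a-tetrahydro-1-benzofuran-2(3H)-one, via Mannich base 9 (not isolated), via methiodide 10 (not isolated)
Conditions: LiN(i-Pr)2, THF, −78 °C; Me2N=CH2 I, −78 to 0 °C; MeI, MeOH, 25 °C; NaHCO3 (aq), CH2Cl2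
Reagents that add atoms: dimethylmethylideneammonium iodide, C[N+](C)=C.[I-]
Why: Lactone enolate Mannich reaction followed by quaternisation and Hofmann-type elimination installs the α-methylene group without creating or touching a stereocentre.

**Step 6**
Reactants: 11
Product: 12 1,8-lactone of 8α-hydroxy-6β-methyl-3,4,6,7,8,8aβ-hexahydronaphthalene-1-carboxylic acid
Conditions: second-generation Grubbs catalyst RuCl2(H2IMes)(PCy3)(=CHPh) (5 mol %), toluene, 80 °C
Reagents that add atoms: none
Why: Ring-closing metathesis between the α-methylene lactone and the terminal alkene closes ring B as a cyclohexene with loss of ethylene, the trisubstituted C4a=C5 alkene being inert.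

**Step 7**
Reactants: 12
Product: 14 2-[6β-methyl-8α-(triethylsilyloxy)-3,4,6,7,8,8aβ-hexahydronaphthalen-1-yl]propan-2-ol, via diol 13 (not isolated)
Conditions: MeLi (3.2 equiv), THF, −78 to 0 °C; then Et3SiCl (1.1 equiv), −78 to −20 °C; H2O
Reagents that add atoms: methyllithium, [Li]C; chlorotriethylsilane, CC[Si](Cl)(CC)CC
Why: Double 1,2-addition of methyllithium opens the lactone to the tertiary allylic carbinol and frees the C8 alkoxide, which as the less hindered secondary alkoxide is silylated selectively in the same flask with no change at any stereocentre.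

**Step 8**
Reactants: 14
Product: 15 1β,2β-epoxide of 14
Conditions: VO(acac)2 (5 mol %), t-BuOOH (1.5 equiv), CH2Cl2, 0 °C
Reagents that add atoms: tert-butyl hydroperoxide, CC(C)(C)OO
Why: Hydroxyl-directed vanadium-catalysed epoxidation of the tertiary allylic alcohol delivers oxygen to the β face because the peri C8 silyl ether blocks the α face, which sets C1 and C2 of the epoxide and leaves the remote C4a=C5 alkene alone.

**Step 9**
Reactants: 15
Product: 16 1-[2β-hydroxy-1α,6β-dimethyl-8α-(triethylsilyloxy)-1,2,3,4,6,7,8,8aβ-octahydronaphthalen-1β-yl]ethan-1-one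
Conditions: ZnBr2 (20 mol %), CH2Cl2, 0 to 25 °C
Reagents that add atoms: none
Why: Semipinacol rearrangement of a tertiary α-hydroxy epoxide, in which a methyl group shifts from the carbinol carbon to C1 anti to the breaking C1–O bond so that the quaternary centre forms with inversion (methyl α, acetyl β) and the carbinol carbon becomes the ketone.

**Step 10**
Reactants: 16
Product: 18 1β-acetyl-1α,6β-dimethyl-8α-(triethylsilyloxy)-6,7,8,8aβ-tetrahydronaphthalen-2(1H)-one, via diketone 17 (not isolated)
Conditions: IBX (3.0 equiv), DMSO/fluorobenzene, 65 °C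
Reagents that add atoms: none
Why: IBX oxidises the secondary alcohol and then dehydrogenates the ring ketone at C3–C4, the only available α,β-CH–CH pair (C1 is quaternary, the acetyl has no β-hydrogen), giving the dienone conjugated with C4a=C5 while the hindered secondary silyl ether survives.

**Step 11**
Reactants: 18
Product: 20 3-hydroxy-1-[2α-hydroxy-1α,2β,6β-trimethyl-8α-(triethylsilyloxy)-1,2,6,7,8,8aβ-hexahydronaphthalen-1β-yl]propan-1-one, via methyl ketone carbinol 19 (not isolated)
Conditions: LiN(SiMe3)2 (1.1 equiv), THF, −78 °C; MeLi (1.3 equiv), −78 °C; CH2O (THF solution, excess), −78 °C; AcOH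
Reagents that add atoms: methyllithium, [Li]C; formaldehyde, C=O
Why: The acetyl group is masked as its lithium enolate, methyllithium then adds 1,2 to the only free carbonyl (C2) from the β face anti to the axial C1 methyl of the lithium-bridged enolate–ketone chelate (C2 methyl β, hydroxyl α), and the enolate is finally trapped by formaldehyde in an aldol reaction at −78 °C.

**Step 12**
Reactants: 20
Product: 21 primary tert-butyldiphenylsilyl ether of 20
Conditions: t-BuPh2SiCl, imidazole, CH2Cl2, 0 °C
Reagents that add atoms: tert-butyl(chloro)diphenylsilane, CC(C)(C)[Si](Cl)(c1ccccc1)c1ccccc1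
Why: Silylation of the unhindered primary alcohol, the tertiary C2 alcohol being unreactive, protects it for the later acylation at C8.

**Step 13**
Reactants: 21
Product: 22 3-(tert-butyldiphenylsilyloxy)-1-[2α,8α-dihydroxy-1α,2β,6β-trimethyl-1,2,6,7,8,8aβ-hexahydronaphthalen-1β-yl]propan-1-one
Conditions: HF·pyridine, pyridine, THF, 0 °C
Reagents that add atoms: none
Why: Buffered fluoride cleaves the triethylsilyl ether much faster than the tert-butyldiphenylsilyl ether and spares the acid-sensitive tertiary dienylic alcohol; the C8 hydroxyl and the β-acyl group are trans and do not close to a lactol.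

**Step 14**
Reactants: 22; 23 acryloyl chloride
Product: 24 C8 acrylate of 22
Conditions: i-Pr2NEt, DMAP (cat.), CH2Cl2, −20 to 0 °C
Reagents that add atoms: none
Why: Acylation of the hindered axial secondary alcohol with a small reactive acid chloride, under which the tertiary alcohol is not acylated.

**Step 15**
Reactants: 25 (E)-3-ethoxy-2-methylprop-2-enal; 26 vinylmagnesium bromide
Product: 28 (E)-2-methylpenta-2,4-dienal, via dienol 27 (not isolated)
Conditions: THF, −78 to 0 °C; then 1 M HCl, 0 to 25 °C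
Reagents that add atoms: none
Why: 1,2-Addition of the Grignard reagent to the vinylogous formate followed by acid hydrolysis of the enol ether with allylic transposition gives the thermodynamically favoured (E)-2-methyl-2-enal.

**Step 16**
Reactants: 24; 28
Product: 30 C8 (2S,3R,4E)-3-hydroxy-2,4-dimethylhepta-4,6-dienoate of the core, via silyl ether 29 (not isolated)
Conditions: Rh(Phebox-i-Pr)(OAc)2(H2O) (2 mol %, enantiomer giving the (2S,3R) side chain), HSiMe(OEt)2 (1.6 equiv), toluene, 50 °C; then MeOH, aqueous NaHCO3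
Reagents that add atoms: none
Why: Proposed new method: a catalyst-controlled anti-selective reductive aldol used as a fragment coupling, in which the rhodium hydride formed from the silane adds to the acrylate of the hindered core alcohol and the resulting rhodium enolate adds to the enal carbonyl in a closed transition state inside the chiral bis(oxazolinyl)phenyl pocket to set C2 (S) and C3 (R) of the side chain anti; the closest known reaction is the Rh(Phebox)-catalysed reductive aldol of tert-butyl acrylate with simple aldehydes, whose bulky ester is mimicked here by the C8 carbinol, and the ligand enantiomer is to be confirmed on a model acrylate.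

**Step 17**
Reactants: 30
Product: 31 C8 (2S,3R,4E)-3-hydroxy-2,4-dimethylhepta-4,6-dienoate of the desilylated core (triol)
Conditions: Bu4NF, AcOH (1:1), THF, 0 to 25 °C
Reagents that add atoms: none
Why: Buffered fluoride removes the silyl ether without β-elimination or retro-aldol of the β-hydroxy ketone and β-hydroxy ester.

**Step 18**
Reactants: 32 propiolic acid
Product: 33 (E)-3-iodoacrylic acid
Conditions: 57% aqueous HI, 95 °C
Reagents that add atoms: hydrogen iodide, I
Why: Conjugate hydroiodination in which the kinetic (Z) adduct equilibrates at 95 °C to the thermodynamic (E) acid.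

**Step 19**
Reactants: 33; 34 propyne
Product: 35 (E)-hex-2-en-4-ynoic acid
Conditions: PdCl2(PPh3)2 (2 mol %), CuI (4 mol %), Et3N, THF, 25 °C
Reagents that add atoms: none
Why: Sonogashira coupling of the vinyl iodide with retention of the (E) geometry.

**Step 20**
Reactants: 35
Product: 36 (2E,4Z)-5-iodohexa-2,4-dienoic acid
Conditions: NaI, AcOH, 90 °C
Reagents that add atoms: sodium iodide, [Na+].[I-]
Why: Vinylogous conjugate hydroiodination of the enynoic acid, in which iodide adds to the alkyne carbon remote from the carboxyl and anti protonation gives the (Z) vinyl iodide (iodine cis to C3) that fixes the future 4Z double bond.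

**Step 21**
Reactants: 31; 36
Product: 37 Calbistrin D
Conditions: Pd(OAc)2 (10 mol %), Bu4NCl, NaHCO3, DMF, 35 °C, dark
Reagents that add atoms: none
Why: Heck reaction under ligand-free phase-transfer conditions, in which the vinylpalladium species keeps its (Z) geometry, adds to the terminal carbon of the diene and β-hydride elimination gives the 6E alkene, completing the (2E,4Z,6E,8E)-tetraenoic acid without protecting groups.

**Compound list**
1 | (R)-5-methylcyclohex-2-en-1-one | O=C1C[C@H](C)CC=C1 | starting material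
2 | but-3-en-1-ylmagnesium bromide | C=CCC[Mg]Br | starting material
3 | {[(3R,5R)-3-(but-3-en-1-yl)-5-methylcyclohex-1-en-1-yl]oxy}trimethylsilane (butenyl trans to methyl) | C[Si](C)(C)OC1=C[C@H](CCC=C)C[C@@H](C)C1 | intermediate
4 | (R)-3-(but-3-en-1-yl)-5-methylcyclohex-2-en-1-one | O=C1C[C@H](C)CC(CCC=C)=C1 | intermediate
5 | methyl bromoacetate | COC(=O)CBr | starting material
6 | methyl 2-[(1R,4S)-2-(but-3-en-1-yl)-4-methyl-6-oxocyclohex-2-en-1-yl]acetate | O=C1C[C@H](C)C=C(CCC=C)[C@H]1CC(=O)OC | intermediate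
7 | methyl 2-[(1R,4S,6S)-2-(but-3-en-1-yl)-6-hydroxy-4-methylcyclohex-2-en-1-yl]acetate | O[C@H]1C[C@H](C)C=C(CCC=C)[C@H]1CC(=O)OC | intermediate
8 | (3aR,6S,7aS)-4-(but-3-en-1-yl)-6-methyl-3a,6,7,7a-tetrahydro-1-benzofuran-2(3H)-one (cis-fused) | O1[C@H]2C[C@H](C)C=C(CCC=C)[C@H]2CC1=O | intermediate
9 | 3-[(dimethylamino)methyl] derivative of 8 (C3 epimers) | O1[C@H]2C[C@H](C)C=C(CCC=C)[C@H]2C(CN(C)C)C1=O | intermediate
10 | trimethylammonium iodide of 9 | O1[C@H]2C[C@H](C)C=C(CCC=C)[C@H]2C(C[N+](C)(C)C)C1=O.[I-] | intermediate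
11 | (3aS,6S,7aS)-4-(but-3-en-1-yl)-6-methyl-3-methylidene-3a,6,7,7a-tetrahydro-1-benzofuran-2(3H)-one | O1[C@H]2C[C@H](C)C=C(CCC=C)[C@H]2C(=C)C1=O | intermediate
12 | 1,8-lactone of 8α-hydroxy-6β-methyl-3,4,6,7,8,8aβ-hexahydronaphthalene-1-carboxylic acid | O=C1O[C@H]2C[C@H](C)C=C3CCC=C1[C@H]32 | intermediate
13 | 2-(8α-hydroxy-6β-methyl-3,4,6,7,8,8aβ-hexahydronaphthalen-1-yl)propan-2-ol | O[C@H]1C[C@H](C)C=C2CCC=C(C(C)(C)O)[C@H]21 | intermediate
14 | 2-[6β-methyl-8α-(triethylsilyloxy)-3,4,6,7,8,8aβ-hexahydronaphthalen-1-yl]propan-2-ol | CC[Si](CC)(CC)O[C@H]1C[C@H](C)C=C2CCC=C(C(C)(C)O)[C@H]21 | intermediate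
15 | 1β,2β-epoxide of 14 | CC[Si](CC)(CC)O[C@H]1C[C@H](C)C=C2CC[C@@H]3O[C@]3(C(C)(C)O)[C@H]21 | intermediate
16 | 1-[2β-hydroxy-1α,6β-dimethyl-8α-(triethylsilyloxy)-1,2,3,4,6,7,8,8aβ-octahydronaphthalen-1β-yl]ethan-1-one | CC[Si](CC)(CC)O[C@H]1C[C@H](C)C=C2CC[C@H](O)[C@](C)(C(C)=O)[C@H]21 | intermediate
17 | 1β-acetyl-1α,6β-dimethyl-8α-(triethylsilyloxy)-3,4,6,7,8,8aβ-hexahydronaphthalen-2(1H)-one | CC[Si](CC)(CC)O[C@H]1C[C@H](C)C=C2CCC(=O)[C@](C)(C(C)=O)[C@H]21 | intermediate
18 | 1β-acetyl-1α,6β-dimethyl-8α-(triethylsilyloxy)-6,7,8,8aβ-tetrahydronaphthalen-2(1H)-one | CC[Si](CC)(CC)O[C@H]1C[C@H](C)C=C2C=CC(=O)[C@](C)(C(C)=O)[C@H]21 | intermediate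
19 | 1-[2α-hydroxy-1α,2β,6β-trimethyl-8α-(triethylsilyloxy)-1,2,6,7,8,8aβ-hexahydronaphthalen-1β-yl]ethan-1-one | CC[Si](CC)(CC)O[C@H]1C[C@H](C)C=C2C=C[C@@](C)(O)[C@](C)(C(C)=O)[C@H]21 | intermediate
20 | 3-hydroxy-1-[2α-hydroxy-1α,2β,6β-trimethyl-8α-(triethylsilyloxy)-1,2,6,7,8,8aβ-hexahydronaphthalen-1β-yl]propan-1-one | CC[Si](CC)(CC)O[C@H]1C[C@H](C)C=C2C=C[C@@](C)(O)[C@](C)(C(=O)CCO)[C@H]21 | intermediate
21 | primary tert-butyldiphenylsilyl ether of 20 | CC[Si](CC)(CC)O[C@H]1C[C@H](C)C=C2C=C[C@@](C)(O)[C@](C)(C(=O)CCO[Si](c3ccccc3)(c3ccccc3)C(C)(C)C)[C@H]21 | intermediate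
22 | 3-(tert-butyldiphenylsilyloxy)-1-[2α,8α-dihydroxy-1α,2β,6β-trimethyl-1,2,6,7,8,8aβ-hexahydronaphthalen-1β-yl]propan-1-one | O[C@H]1C[C@H](C)C=C2C=C[C@@](C)(O)[C@](C)(C(=O)CCO[Si](c3ccccc3)(c3ccccc3)C(C)(C)C)[C@H]21 | intermediate
23 | acryloyl chloride | C=CC(=O)Cl | starting material
24 | C8 acrylate of 22 | C=CC(=O)O[C@H]1C[C@H](C)C=C2C=C[C@@](C)(O)[C@](C)(C(=O)CCO[Si](c3ccccc3)(c3ccccc3)C(C)(C)C)[C@H]21 | intermediate
25 | (E)-3-ethoxy-2-methylprop-2-enal | CCO/C=C(\C)C=O | starting material
26 | vinylmagnesium bromide | C=C[Mg]Br | starting material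
27 | (E)-1-ethoxy-2-methylpenta-1,4-dien-3-ol (racemic) | CCO/C=C(\C)C(O)C=C | intermediate
28 | (E)-2-methylpenta-2,4-dienal | C=C/C=C(\C)C=O | intermediate
29 | diethoxy(methyl)silyl ether of 30 | C=C/C=C(\C)[C@H](O[Si](C)(OCC)OCC)[C@H](C)C(=O)O[C@H]1C[C@H](C)C=C2C=C[C@@](C)(O)[C@](C)(C(=O)CCO[Si](c3ccccc3)(c3ccccc3)C(C)(C)C)[C@H]21 | intermediate
30 | C8 (2S,3R,4E)-3-hydroxy-2,4-dimethylhepta-4,6-dienoate of 22 | C=C/C=C(\C)[C@H](O)[C@H](C)C(=O)O[C@H]1C[C@H](C)C=C2C=C[C@@](C)(O)[C@](C)(C(=O)CCO[Si](c3ccccc3)(c3ccccc3)C(C)(C)C)[C@H]21 | intermediate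
31 | desilylated 30 (free primary alcohol; triol) | C=C/C=C(\C)[C@H](O)[C@H](C)C(=O)O[C@H]1C[C@H](C)C=C2C=C[C@@](C)(O)[C@](C)(C(=O)CCO)[C@H]21 | intermediate
32 | propiolic acid | C#CC(=O)O | starting material
33 | (E)-3-iodoacrylic acid | OC(=O)/C=C/I | intermediate
34 | propyne | CC#C | starting material
35 | (E)-hex-2-en-4-ynoic acid | CC#C/C=C/C(=O)O | intermediate
36 | (2E,4Z)-5-iodohexa-2,4-dienoic acid | CC(=C/C=C/C(=O)O)/I | intermediate
37 | Calbistrin D, (2E,4Z,6E,8E,10R,11S)-tetraenoic acid esterified at C12 with the core C8 oxygen | CC(=C/C=C/C(=O)O)/C=C/C=C(\C)[C@H](O)[C@H](C)C(=O)O[C@H]1C[C@H](C)C=C2C=C[C@@](C)(O)[C@](C)(C(=O)CCO)[C@H]21 | target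

**Totals**
Total step count: 21. Longest linear sequence: 17 steps (steps 1–14, 16, 17, 21).

**Three steps most likely to fail**

Step 11 (one-pot enolate masking, C2 methylation and hydroxymethylation). Risks are incomplete discrimination of the two ketones and retro-aldol of the dialkoxide. The fallback sets out from 18 and comes back at 20. Compound 18 is treated with LiN(SiMe3)2 and Me3SiCl to give the isolable acetyl trimethylsilyl enol ether F1. MeLi then adds to the remaining dienone carbonyl to give the tertiary carbinol silyl enol ether F2. A Lewis-acid Mukaiyama hydroxymethylation (aqueous formaldehyde, Sc(OTf)3, THF) gives 20, so no strong base ever meets a free β-hydroxy ketone.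

Step 16 (the proposed new reductive aldol coupling). Risks are low turnover with the hindered acrylate, competing aldehyde hydrosilylation and insufficient catalyst control. The fallback uses only known chemistry, sets out from 22 and 28 and comes back at 31. (R)-4-Benzyl-1,3-oxazolidin-2-one is N-acylated with propanoyl chloride to the imide F3; this enantiomer is chosen by the chelated-enolate model. A magnesium-chloride-catalysed anti aldol with 28 (MgCl2, Et3N, Me3SiCl, EtOAc; then MeOH/CF3CO2H) gives the anti aldol imide F4. Et3SiOTf with 2,6-lutidine gives the silyl ether F5, and LiOH/H2O2 releases the acid F6. Yamaguchi esterification with 22 (2,4,6-trichlorobenzoyl chloride, Et3N, DMAP) gives the ester F7. Bu4NF/AcOH removes both silyl groups to give 31.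

Step 21 (late Heck coupling on the unprotected triol). Risks are Z/E scrambling, π-allyl side reactions of the diene and isomerisation of the allylic alcohol. The fallback builds the tetraene on small fragments before the union; it sets out from 36, 28 and 24 and comes back at 37. Acid 36 is esterified (2-(trimethylsilyl)ethanol, DCC, DMAP) to the ester F8. Heck coupling of F8 with 28 gives the tetraenal ester F9. The aldol union with 24 as in step 16 gives the protected hydroxy ester F10; the aldehyde F9 can equally be used in the auxiliary aldol and esterification sequence above. Bu4NF then removes the silyl ether and the 2-(trimethylsilyl)ethyl ester to give 37.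

**Further compounds**
F1 | step 11 | acetyl trimethylsilyl enol ether of 18 | CC[Si](CC)(CC)O[C@H]1C[C@H](C)C=C2C=CC(=O)[C@](C)(C(=C)O[Si](C)(C)C)[C@H]21
F2 | step 11 | C2 methyl carbinol (2β-methyl, 2α-hydroxy) of F1 | CC[Si](CC)(CC)O[C@H]1C[C@H](C)C=C2C=C[C@@](C)(O)[C@](C)(C(=C)O[Si](C)(C)C)[C@H]21
F3 | step 16 | (R)-4-benzyl-3-propanoyl-1,3-oxazolidin-2-one | CCC(=O)N1[C@H](Cc2ccccc2)COC1=O
F4 | step 16 | (R)-4-benzyl-3-[(2S,3R,4E)-3-hydroxy-2,4-dimethylhepta-4,6-dienoyl]-1,3-oxazolidin-2-one | C=C/C=C(\C)[C@H](O)[C@H](C)C(=O)N1[C@H](Cc2ccccc2)COC1=O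
F5 | step 16 | 3-O-triethylsilyl ether of F4 | C=C/C=C(\C)[C@H](O[Si](CC)(CC)CC)[C@H](C)C(=O)N1[C@H](Cc2ccccc2)COC1=O
F6 | step 16 | (2S,3R,4E)-2,4-dimethyl-3-(triethylsilyloxy)hepta-4,6-dienoic acid | C=C/C=C(\C)[C@H](O[Si](CC)(CC)CC)[C@H](C)C(=O)O
F7 | step 16 | C8 ester of 22 with F6 | C=C/C=C(\C)[C@H](O[Si](CC)(CC)CC)[C@H](C)C(=O)O[C@H]1C[C@H](C)C=C2C=C[C@@](C)(O)[C@](C)(C(=O)CCO[Si](c3ccccc3)(c3ccccc3)C(C)(C)C)[C@H]21
F8 | step 21 | 2-(trimethylsilyl)ethyl (2E,4Z)-5-iodohexa-2,4-dienoate | CC(=C/C=C/C(=O)OCC[Si](C)(C)C)/I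
F9 | step 21 | 2-(trimethylsilyl)ethyl (2E,4Z,6E,8E)-5,9-dimethyl-10-oxodeca-2,4,6,8-tetraenoate | CC(=C/C=C/C(=O)OCC[Si](C)(C)C)/C=C/C=C(\C)C=O
F10 | step 21 | 2-(trimethylsilyl)ethyl ester and primary tert-butyldiphenylsilyl ether of 37 | CC(=C/C=C/C(=O)OCC[Si](C)(C)C)/C=C/C=C(\C)[C@H](O)[C@H](C)C(=O)O[C@H]1C[C@H](C)C=C2C=C[C@@](C)(O)[C@](C)(C(=O)CCO[Si](c3ccccc3)(c3ccccc3)C(C)(C)C)[C@H]21
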